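The target is cut at the C15–C15′ σ-bond in the centre of the E,E-diene C14=C15–C15′=C14′ (carotenoid numbering: ring A C1–C6 with C3=O, chain C7–C15, primes for the ring B half). This bond lies on the pseudo-twofold axis of the retro-polyene: rings A and B carry the same C20 4-ylidene-3,5,5-trimethylcyclohexene–nonatetraenyl skeleton and differ only at C3/C3′. One C20 keto vinylstannane therefore supplies both partners, the iodide by tin–iodine exchange and the S-carbinol stannane by CBS reduction. A stereoretentive Stille sp2–sp2 coupling of the iodohexaenone with the stannylhexaenol forms C15–C15′ and completes the twelve-C=C chromophore in one operation, without protecting groups.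

Key step: step 10

Assumption: the geometry of the exocyclic ring–chain double bonds (C6=C7, C6′=C7′) is set under thermodynamic control when the enal forms in step 2; the E and Z isomers are taken to be separable by chromatography at compounds 6 and 8, the Z isomer to be recyclable by iodine-catalysed equilibration, and all polyenes are handled under argon with exclusion of light.

Step 1
Reactants: 1 ketoisophorone (2,6,6-trimethylcyclohex-2-ene-1,4-dione); 2 ethylene glycol
Product: 3 7,9,9-trimethyl-1,4-dioxaspiro[4.5]dec-6-en-8-one (4-mono-dioxolane of ketoisophorone)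
Conditions: ethylene glycol, p-TsOH·H2O (cat.), toluene, reflux, Dean–Stark
Reagents that add atoms: ethylene glycol 2, OCCO
Why: Acid-catalysed ketalisation with water removal should occur only at the C4 carbonyl (flanked by CH= and CH2), because the C1 carbonyl between the quaternary C6 and the methyl-bearing C2 is too hindered; no stereocentre is formed.

Step 2
Reactants: 3 7,9,9-trimethyl-1,4-dioxaspiro[4.5]dec-6-en-8-one; 4 (Z)-1-bromo-2-ethoxyethene
Product: 6 (2E)-2-(2,6,6-trimethyl-4-oxocyclohex-2-en-1-ylidene)acetaldehyde, via carbinol adduct 5 (not isolated)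
Conditions: 4, n-BuLi, THF, −78 °C; then 3, −78 → −20 °C; then 2 M HCl, THF, rt
Reagents that add atoms: (Z)-1-bromo-2-ethoxyethene 4, CCO/C=C\Br; water, O
Why: Bromine–lithium exchange gives (Z)-2-ethoxyvinyllithium, which should add 1,2 to the non-enolisable ketone of 3, and aqueous acid then unravels the β-hydroxy enol ether of 5 to the enal (a formyl-olefination related to the Meyer–Schuster 1,3-transposition) and cleaves the dioxolane; dehydration can only give the exocyclic alkene because neither ring neighbour carries hydrogen, and the E isomer is collected after chromatography.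

Step 3
Reactants: 6 (2E)-2-(2,6,6-trimethyl-4-oxocyclohex-2-en-1-ylidene)acetaldehyde; 7 2-(triphenylphosphoranylidene)propanal
Product: 8 (2E,4E)-2-methyl-4-(2,6,6-trimethyl-4-oxocyclohex-2-en-1-ylidene)but-2-enal
Conditions: toluene, 80 °C
Reagents that add atoms: 2-(triphenylphosphoranylidene)propanal 7, CC(C=O)=P(c1ccccc1)(c1ccccc1)c1ccccc1
Why: Wittig olefination with a stabilised formyl ylide should react only at the aldehyde (not at the hindered ring ketone) and give the E trisubstituted C8=C9 alkene, as is usual for stabilised ylides.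

Step 4
Reactants: 9 (2E)-3-methylpent-2-en-4-yn-1-ol; 10 tributyltin hydride
Product: 11 (2E,4E)-3-methyl-5-(tributylstannyl)penta-2,4-dien-1-ol
Conditions: Bu3SnH, PdCl2(PPh3)2 (2 mol%), THF, 0 °C → rt
Reagents that add atoms: tributyltin hydride 10, CCCC[SnH](CCCC)CCCC
Why: Palladium-catalysed syn-hydrostannation of the terminal alkyne should place tin on the unhindered terminal carbon and hydrogen cis to it, giving the E vinylstannane while the trisubstituted alkene is untouched.

Step 5
Reactants: 11 (2E,4E)-3-methyl-5-(tributylstannyl)penta-2,4-dien-1-ol; 12 tetrabromomethane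
Product: 13 tributyl[(1E,3E)-5-bromo-3-methylpenta-1,3-dien-1-yl]stannane
Conditions: CBr4, PPh3, CH2Cl2, −20 → 0 °C
Reagents that add atoms: tetrabromomethane 12, BrC(Br)(Br)Br
Why: Appel bromination under neutral conditions should convert the primary allylic alcohol into the bromide by SN2 displacement of the oxyphosphonium group, without protodestannylation or allylic transposition.

Step 6
Reactants: 13 tributyl[(1E,3E)-5-bromo-3-methylpenta-1,3-dien-1-yl]stannane; 14 triethyl phosphite
Product: 15 diethyl [(2E,4E)-3-methyl-5-(tributylstannyl)penta-2,4-dien-1-yl]phosphonate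
Conditions: P(OEt)3 (neat), 90 °C
Reagents that add atoms: triethyl phosphite 14, CCOP(OCC)OCC
Why: Michaelis–Arbuzov reaction, in which SN2 attack of phosphorus at the primary allylic bromide and loss of bromoethane should give the phosphonate with both alkene geometries and the vinylstannane preserved.

Step 7
Reactants: 8 (2E,4E)-2-methyl-4-(2,6,6-trimethyl-4-oxocyclohex-2-en-1-ylidene)but-2-enal; 15 diethyl [(2E,4E)-3-methyl-5-(tributylstannyl)penta-2,4-dien-1-yl]phosphonate
Product: 16 (4E)-4-[(2E,4E,6E,8E)-3,7-dimethyl-9-(tributylstannyl)nona-2,4,6,8-tetraen-1-ylidene]-3,5,5-trimethylcyclohex-2-en-1-one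
Conditions: 15, LiHMDS, THF, −78 °C; then 8, −78 → 0 °C
Reagents that add atoms: none
Why: Horner–Wadsworth–Emmons olefination of the aldehyde with the lithiated allylic phosphonate at low temperature should form C10=C11 with E selectivity (reversible addition, then elimination of phosphate) faster than any reaction at the hindered, conjugated ring ketone.

Step 8
Reactants: 16 (4E)-4-[(2E,4E,6E,8E)-3,7-dimethyl-9-(tributylstannyl)nona-2,4,6,8-tetraen-1-ylidene]-3,5,5-trimethylcyclohex-2-en-1-one; 17 iodine
Product: 18 (4E)-4-[(2E,4E,6E,8E)-9-iodo-3,7-dimethylnona-2,4,6,8-tetraen-1-ylidene]-3,5,5-trimethylcyclohex-2-en-1-one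
Conditions: I2 (1.0 equiv), CH2Cl2, −78 → 0 °C, dark
Reagents that add atoms: iodine 17, II
Why: Iododestannylation, an electrophilic ipso-substitution of the C(sp2)–Sn bond that proceeds with retention of the E geometry and should be much faster than any addition of iodine to the electron-poor polyene.

Step 9
Reactants: 16 (4E)-4-[(2E,4E,6E,8E)-3,7-dimethyl-9-(tributylstannyl)nona-2,4,6,8-tetraen-1-ylidene]-3,5,5-trimethylcyclohex-2-en-1-one
Product: 19 (1S,4E)-4-[(2E,4E,6E,8E)-3,7-dimethyl-9-(tributylstannyl)nona-2,4,6,8-tetraen-1-ylidene]-3,5,5-trimethylcyclohex-2-en-1-ol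
Conditions: (R)-2-methyl-CBS-oxazaborolidine (20 mol%), catecholborane, toluene, −78 → −40 °C; then MeOH, aq. NaHCO3
Reagents that add atoms: none
Why: Corey–Bakshi–Shibata reduction, in which the carbonyl is expected to bind the (R)-oxazaborolidine–borane complex with its sp2 C4 flank as the large group, so that 1,2-hydride delivery sets the C3 carbinol centre as S under catalyst control; the s-trans ring enone disfavours conjugate reduction and the vinylstannane is inert.

Step 10
Reactants: 18 (4E)-4-[(2E,4E,6E,8E)-9-iodo-3,7-dimethylnona-2,4,6,8-tetraen-1-ylidene]-3,5,5-trimethylcyclohex-2-en-1-one; 19 (1S,4E)-4-[(2E,4E,6E,8E)-3,7-dimethyl-9-(tributylstannyl)nona-2,4,6,8-tetraen-1-ylidene]-3,5,5-trimethylcyclohex-2-en-1-ol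
Product: 20 (3′S,all-E)-3′-hydroxy-4′,5′-didehydro-4,5′-retro-β,β-caroten-3-one (eschscholtzxanthone)
Conditions: Pd2(dba)3·CHCl3 (2.5 mol%), AsPh3 (20 mol%), NMP, rt, dark, argon
Reagents that add atoms: none
Why: Stille cross-coupling, in which zerovalent palladium inserts into the C15–I bond of 18 with retention, the C15′–Sn bond of 19 transmetalates with retention, and reductive elimination forms the C15–C15′ σ-bond of the central diene. The closest known reaction type is the palladium-catalysed coupling of polyenyl iodides with polyenylstannanes used to assemble conjugated polyenes. No ring is closed and no stereocentre is created; the (3′S) carbinol set in step 9 is remote and should be untouched under the neutral conditions. The step needs retention of the E geometry at C14=C15 and C14′=C15′ and no scrambling of the other ten C=C bonds, which the stereospecific elementary steps, the weakly bound AsPh3 ligand (fast transmetalation at room temperature) and exclusion of light should secure. Chemoselectivity rests on the exclusive reactivity of the C(sp2)–I and C(sp2)–Sn termini, so the ring A enone and the free allylic hydroxyl of ring B need no protection.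

Compound list
1 | ketoisophorone (2,6,6-trimethylcyclohex-2-ene-1,4-dione) | CC1=CC(=O)CC(C)(C)C1=O | starting material
2 | ethylene glycol | OCCO | starting material
3 | 7,9,9-trimethyl-1,4-dioxaspiro[4.5]dec-6-en-8-one | CC1=CC2(OCCO2)CC(C)(C)C1=O | intermediate
4 | (Z)-1-bromo-2-ethoxyethene | CCO/C=C\Br | starting material
5 | 8-[(Z)-2-ethoxyethenyl]-7,9,9-trimethyl-1,4-dioxaspiro[4.5]dec-6-en-8-ol (carbinol adduct, racemic, not isolated) | CCO/C=C\C1(O)C(C)=CC2(OCCO2)CC1(C)C | intermediate
6 | (2E)-2-(2,6,6-trimethyl-4-oxocyclohex-2-en-1-ylidene)acetaldehyde | CC1=CC(=O)CC(C)(C)\C1=C/C=O | intermediate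
7 | 2-(triphenylphosphoranylidene)propanal | CC(C=O)=P(c1ccccc1)(c1ccccc1)c1ccccc1 | starting material
8 | (2E,4E)-2-methyl-4-(2,6,6-trimethyl-4-oxocyclohex-2-en-1-ylidene)but-2-enal | CC1=CC(=O)CC(C)(C)\C1=C/C=C(C)/C=O | intermediate
9 | (2E)-3-methylpent-2-en-4-yn-1-ol | C#C/C(C)=C/CO | starting material
10 | tributyltin hydride | CCCC[SnH](CCCC)CCCC | starting material
11 | (2E,4E)-3-methyl-5-(tributylstannyl)penta-2,4-dien-1-ol | CCCC[Sn](CCCC)(CCCC)/C=C/C(C)=C/CO | intermediate
12 | tetrabromomethane | BrC(Br)(Br)Br | starting material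
13 | tributyl[(1E,3E)-5-bromo-3-methylpenta-1,3-dien-1-yl]stannane | CCCC[Sn](CCCC)(CCCC)/C=C/C(C)=C/CBr | intermediate
14 | triethyl phosphite | CCOP(OCC)OCC | starting material
15 | diethyl [(2E,4E)-3-methyl-5-(tributylstannyl)penta-2,4-dien-1-yl]phosphonate | CCOP(=O)(OCC)C/C=C(C)/C=C/[Sn](CCCC)(CCCC)CCCC | intermediate
16 | (4E)-4-[(2E,4E,6E,8E)-3,7-dimethyl-9-(tributylstannyl)nona-2,4,6,8-tetraen-1-ylidene]-3,5,5-trimethylcyclohex-2-en-1-one | CC1=CC(=O)CC(C)(C)\C1=C/C=C(C)/C=C/C=C(C)/C=C/[Sn](CCCC)(CCCC)CCCC | intermediate
17 | iodine | II | starting material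
18 | (4E)-4-[(2E,4E,6E,8E)-9-iodo-3,7-dimethylnona-2,4,6,8-tetraen-1-ylidene]-3,5,5-trimethylcyclohex-2-en-1-one | CC1=CC(=O)CC(C)(C)\C1=C/C=C(C)/C=C/C=C(C)/C=C/I | intermediate
19 | (1S,4E)-4-[(2E,4E,6E,8E)-3,7-dimethyl-9-(tributylstannyl)nona-2,4,6,8-tetraen-1-ylidene]-3,5,5-trimethylcyclohex-2-en-1-ol | CC1=C[C@@H](O)CC(C)(C)\C1=C/C=C(C)/C=C/C=C(C)/C=C/[Sn](CCCC)(CCCC)CCCC | intermediate
20 | (3′S,all-E)-3′-hydroxy-4′,5′-didehydro-4,5′-retro-β,β-caroten-3-one: (4E)-4-ylidene-3,5,5-trimethylcyclohex-2-en-1-one (ring A) and (4S)-4-hydroxy-2,6,6-trimethylcyclohex-2-en-1-ylidene (ring B) joined by the all-E 3,7,12,16-tetramethyloctadeca-2,4,6,8,10,12,14,16-octaene-1,18-diylidene chain | CC1=CC(=O)CC(C)(C)\C1=C/C=C(C)/C=C/C=C(C)/C=C/C=C/C(C)=C/C=C/C(C)=C/C=C1/C(C)=C[C@@H](O)CC1(C)C | target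

Total step count: 10. Longest linear sequence: 6 steps (steps 1, 2, 3, 7, 9, 10).

Steps most likely to fail

Step 9 (CBS reduction). The risk is insufficient facial discrimination between the sp2 C4–H flank and the neopentyl-like C2H2 flank of the carbonyl, together with slow hydride transfer to the strongly conjugated ketone that lets unselective background reduction compete. The fallback fixes the stereocentre on the ring before the chain is built; it sets out from 1 and comes back at 19. Noyori-type asymmetric transfer hydrogenation of 1 (RuCl(p-cymene)[(S,S)-TsDPEN], iPrOH, rt), which should reduce only the less hindered C4 carbonyl, gives (4S)-4-hydroxy-2,6,6-trimethylcyclohex-2-en-1-one F1. TBSCl and imidazole in DMF give the silyl ether F2. Addition of (Z)-2-ethoxyvinyllithium (from 4 and n-BuLi, THF, −78 °C) gives the tertiary carbinol F3, which is not isolated but collapsed with cold dilute aqueous oxalic acid to the silyloxy enal F4. Wittig reaction with 7 gives the silyloxy trienal F5, HWE reaction with lithiated 15 gives the silyl-protected stannane F6, and TBAF in THF then releases 19.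

Step 10 (Stille coupling). The risk is slow transmetalation, which would allow homocoupling of the stannane, protodestannylation, or palladium-mediated E/Z isomerisation, above all at the labile C6=C7 bond of the ketone half. The fallback replaces the cross-coupling by a symmetrical dimerisation followed by desymmetrisation; it sets out from 16 and comes back at 20. CuCl-mediated oxidative homocoupling of the alkenylstannane 16 (CuCl, DMF, rt, dark) should form the same C15–C15′ bond and give the symmetrical dione rhodoxanthin F7. Reduction of only one of its two equivalent ring carbonyls under the conditions of step 9, with a substoichiometric amount of catecholborane and stopped at partial conversion, gives 20. It differs in polarity from recovered F7 (recycled) and from doubly reduced material, so chromatographic separation should be possible.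

Step 7 (HWE olefination). The risk is proton transfer from the enolisable ring ketone to the phosphonate anion, leading to incomplete olefination and aldol-type self-condensation, with possible loss of E selectivity at C10=C11. The fallback keeps the ring carbonyl masked through the chain extension; it sets out from the carbinol adduct 5 (made from 3 as in step 2) and comes back at 16. Quenching the addition mixture with cold dilute aqueous oxalic acid instead of HCl should unravel only the enol ether and leave the dioxolane, giving the ketal enal F8. Wittig reaction with 7 gives the ketal trienal F9, and HWE reaction with lithiated 15, now without any enolisable carbonyl group, gives the ketal stannane F10. PPTS in wet acetone at rt then removes the dioxolane to give 16.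

Further compounds
F1 | step 9 | (4S)-4-hydroxy-2,6,6-trimethylcyclohex-2-en-1-one | CC1=C[C@@H](O)CC(C)(C)C1=O
F2 | step 9 | (4S)-4-[(tert-butyldimethylsilyl)oxy]-2,6,6-trimethylcyclohex-2-en-1-one | CC1=C[C@@H](O[Si](C)(C)C(C)(C)C)CC(C)(C)C1=O
F3 | step 9 | (4S)-4-[(tert-butyldimethylsilyl)oxy]-1-[(Z)-2-ethoxyethenyl]-2,6,6-trimethylcyclohex-2-en-1-ol (C1 epimers, not isolated) | CCO/C=C\C1(O)C(C)=C[C@@H](O[Si](C)(C)C(C)(C)C)CC1(C)C
F4 | step 9 | (2E)-2-[(4S)-4-[(tert-butyldimethylsilyl)oxy]-2,6,6-trimethylcyclohex-2-en-1-ylidene]acetaldehyde | CC1=C[C@@H](O[Si](C)(C)C(C)(C)C)CC(C)(C)\C1=C/C=O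
F5 | step 9 | (2E,4E)-4-[(4S)-4-[(tert-butyldimethylsilyl)oxy]-2,6,6-trimethylcyclohex-2-en-1-ylidene]-2-methylbut-2-enal | CC1=C[C@@H](O[Si](C)(C)C(C)(C)C)CC(C)(C)\C1=C/C=C(C)/C=O
F6 | step 9 | tert-butyldimethylsilyl ether of 19 | CC1=C[C@@H](O[Si](C)(C)C(C)(C)C)CC(C)(C)\C1=C/C=C(C)/C=C/C=C(C)/C=C/[Sn](CCCC)(CCCC)CCCC
F7 | step 10 | rhodoxanthin ((all-E)-4′,5′-didehydro-4,5′-retro-β,β-carotene-3,3′-dione) | CC1=CC(=O)CC(C)(C)\C1=C/C=C(C)/C=C/C=C(C)/C=C/C=C/C(C)=C/C=C/C(C)=C/C=C1/C(C)=CC(=O)CC1(C)C
F8 | step 7 | (2E)-2-(7,9,9-trimethyl-1,4-dioxaspiro[4.5]dec-6-en-8-ylidene)acetaldehyde | CC1=CC2(OCCO2)CC(C)(C)\C1=C/C=O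
F9 | step 7 | (2E,4E)-2-methyl-4-(7,9,9-trimethyl-1,4-dioxaspiro[4.5]dec-6-en-8-ylidene)but-2-enal | CC1=CC2(OCCO2)CC(C)(C)\C1=C/C=C(C)/C=O
F10 | step 7 | ethylene ketal of 16 | CC1=CC2(OCCO2)CC(C)(C)\C1=C/C=C(C)/C=C/C=C(C)/C=C/[Sn](CCCC)(CCCC)CCCC
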